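## Analysis of the target

The target is a phlorotannin of the fucofuroeckol type. A 3,5-dihydroxyphenyl ether (ring A) hangs from a dibenzo-1,4-dioxin; one dioxin benzene ring is ring B, and the other (ring D) is also one half of a dibenzofuran (furan ring plus ring F).

Labels used throughout: B1 (ring A ether), B2 (OH), B3 (H), B4 (OH), B5 and B6 (dioxin carbons); D1 (dioxin O), D2 (OH), D3 (H), D4 (furan O), D5 (bond to ring F), D6 (dioxin O). The dioxin bonds are B5–O–D6 and B6–O–D1. D1/D2/D3/D4/D5/D6 are C8/C7/C6/C5a/C9a/C9 of the dibenzofuran, and ring F carries hydroxyls at C1 and C3.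

There is no stereocenter, so the whole problem is regiochemistry on three heavily oxygenated benzene rings. The seven free phenols make the compound electron-rich and prone to air oxidation, so they are carried as methyl ethers and released in the last step.

The hard points are three: the orientation of the unsymmetrical dioxin; the D6 oxygen, which sits in the bay of the dibenzofuran close to the C1 oxygen of ring F (estimated from standard bond lengths at well under 3 Å); and telling the B1 oxygen from the B4 oxygen.

The strategy rests on ring B. Its oxygens at B1 and B4 are para to each other and flank B6 and B5, so ring B can be carried as a 1,4-benzoquinone in which chlorides at B5 and B6 are vinylogous acid chlorides. A methoxy group at B2 turns the B4 carbonyl into a vinylogous ester, which leaves B5 (conjugated to the B1 carbonyl) the more electrophilic of the two. Both dioxin C–O bonds can then be made by addition–elimination under mild base, and reduction returns the two carbonyls as the B1 and B4 oxygens.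

## Retrosynthetic reasoning

**22 from 21.** The seven O–H bonds are cut first: every phenol of 22 is masked as a methyl ether in 21. A free polyphenol would be oxidised or deprotonated in every base-mediated step, so the unmasking comes last. The forward step must cleave seven aryl methyl ethers without touching the three diaryl ether bonds or the furan.

**21 from 19 and 20.** The B1–O bond to ring A is cut next. Ring A is the simplest, symmetrical fragment and is bought as bromide 20. Attaching it last keeps a bulky aryl group away from B1 while the dioxin is built, and 19 offers B1 as its only free phenol. The forward reaction is a copper-catalysed etherification of a phenol flanked by two oxygen substituents.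

**19 from 18, 18 from 17.** The B4 methyl group is removed to give hydroquinone 18, and 18 is the reduced form of quinone 17. This is where the quinone carbonyls become the B1 and B4 oxygens. The forward steps must reduce 17 and then alkylate only the B4 hydroxyl, which has a hydrogen neighbour (B3), while B1 is flanked by the B2 methoxy group and the dioxin oxygen.

**17 from 16 (key disconnection).** The B6–O bond to the D1 oxygen is cut, opening the dioxin ring to the chloroquinone 16. This bond is cut and not B5–O because B6 is the less electrophilic of the two quinone carbons (the B5 aryloxy group pushes electrons onto it and the B2 methoxy group deactivates the B4 carbonyl); it is best made intramolecularly, with chloride as the leaving group. The forward step must close at B6 faster than the D1 phenoxide attacks B5 in the ipso sense, since that path would move the quinone from one catechol oxygen to the other and turn ring B round. The orientation set in the preceding bond is therefore retained only if ring closure outruns this transposition, and the conditions of the step are chosen with that in mind.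

**16 from 15, 15 from 12 and 14.** The D1 hydroxyl of 16 is masked as a 2-(trimethylsilyl)ethyl ether in 15, and the B5–O bond to the D6 oxygen is cut to phenol 12 and dichloroquinone 14. The D6 oxygen has to attack first, because the intermolecular substitution goes to the chloride conjugated to the carbonyl that the methoxy group does not deactivate, and that carbon is B5. The mask on D1 is an alkyl ether, which cannot migrate to the neighbouring phenoxide as a silyl or acyl group would. It is removed with acid so that 16 can be isolated before any base is added, and its cleavage releases no carbon electrophile toward ring F.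

**14 from 13.** The C5–OMe bond of 14 is traced to the parent dichloroquinone 13 by conjugate addition of the alcohol to the unsubstituted enone carbon and re-oxidation, for which a second equivalent of 13 serves.

**12 from 10, 10 from 9, 9 from 8.** The D6 (C9) oxygen is traced to a formyl group by aryl migration to peracid oxygen, and the formyl group to the C9–H of phenol 8. Ring F is far more nucleophilic than C9 toward any free electrophile, so only a reagent delivered by the D1 phenoxide can reach C9; a magnesium phenoxide-directed formylation does this, with C7 blocked by its methoxy group. The D1 hydroxyl is capped between the two operations, so the two oxygens of the catechol end up distinguished without a selective protection.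

**8 from 7, 7 from 6.** The benzyl ether is put back on D1, and the furan C4a–O bond is cut to biaryl phenol 6. Ring F can then come from a simple 2,4-dimethoxyphenyl unit. The forward step is a phenol-directed C–H activation and C–O cyclisation at the only free ortho carbon of ring F; the benzyl ether ensures that a single phenol binds the metal.

**6 from 4, 4 from 2 and 3, 2 from 1.** The D4 phenol comes from the formyl group of 4 by peracid oxidation, the D5–C9b biaryl bond from a Suzuki coupling of bromide 2 with boronic acid 3, and the bromide from bromination of 1 para to its methoxy group. The vanillin skeleton of 1 maps directly onto ring D: OMe is D2, the benzyl ether is D1, CHO becomes D4 and the bromide marks D5.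

## Alternatives that were turned down

**Alternative 1: bay-tethered macrocycle, transannular biaryl coupling.**
- Disconnection: the D5–C9b biaryl bond of the dibenzofuran, in a ring D–O–ring F diaryl ether whose two bay oxygens (on D6 and on C1 of ring F) are tied by a tetraisopropyldisiloxane bridge, the twelve-membered macrocycle A1.
- Forward key step: oxidative dehydrogenative coupling across the ring joins the two carbons lying between the ether oxygen and the tethered oxygen and closes the furan, giving the bridged dibenzofuran A2.
- For it: the tether lets only one pair of carbons meet, and the D6 oxygen is in place before the bay exists. On this point it is stronger than the chosen route, which formylates the crowded C9 of 8 late.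
- Against it: every free carbon of both rings lies between two oxygens, so the tether alone must direct the coupling, against intermolecular coupling and over-oxidation of such electron-rich ethers. Aryl silyl ethers are fragile under the Lewis-acidic oxidants these couplings need. Building and removing the tether costs about three steps. Removing the bridge from A2 frees two bay phenols at once, so D6 must still be told apart from C1.
- Comparison: the step solves the dibenzofuran, not the dioxin. The chosen strategy makes the dibenzofuran by standard cross-coupling and spends its risk on the dioxin orientation, which is the harder problem.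

**Alternative 2: squarate ring expansion builds ring D.**
- Disconnection: ring D itself, traced to the cyclobutenone A3 (3-(benzyloxy)-2-(2-fluoro-4,6-dimethoxyphenyl)-4-hydroxy-4-(1-methoxyvinyl)cyclobut-2-en-1-one), derived from a squaric ester.
- Forward key step: heating opens A3 to a dienylketene; the ketene carbon (later D4) bonds to the vinyl terminus (later D3) in a six-electron closure, and tautomerisation gives hydroquinone A4 with ring F already on D5. The D4 hydroxyl would later displace fluoride to close the furan.
- For it: ring D is made hexasubstituted in one thermal step with regiochemistry fixed by the order of additions. The D6 oxygen is present from the start and distinguished (benzyl) from D1 (free), which is again stronger than late bay formylation. The furan closes without a transition metal.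
- Against it: A3 needs three successive regiocontrolled additions to the four-membered ring, one of them an ortho-disubstituted aryl nucleophile. The protection pattern of A4 is the reverse of what the quinone chemistry needs (D6 free, D1 masked), so groups must be exchanged. Fluoride displacement on a ring bearing two methoxy groups needs forcing conditions beside an air-sensitive hydroquinone.
- Comparison: the step count to an equivalent of 12 is no lower than the eight steps of the chosen route, and the dioxin remains unsolved. The chosen route gets the needed protection pattern directly from the formylation order.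

**Alternative 3: photochemical ketene benzannulation grows ring F.**
- Disconnection: three C–C bonds of ring F, cut back to the benzofuranyl diazoketone A5 (1-[5-(benzyloxy)-6-methoxy-1-benzofuran-2-yl]-2-diazoethan-1-one) and ethoxyacetylene A6.
- Forward key step: irradiation triggers Wolff rearrangement to a hetarylketene, (2+2) cycloaddition with A6, four-electron opening of the cyclobutenone and six-electron closure onto C3 of the benzofuran, giving 8-(benzyloxy)-3-ethoxy-7-methoxydibenzofuran-1-ol A7.
- For it: three bonds form in one operation, with the C1 hydroxyl distinguished from the C3 ether and the regiochemistry set by alkyne polarity. In bonds made per step it is stronger than the Suzuki, peracid and cyclisation sequence chosen here.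
- Against it: A5 needs a benzofuran-2-carboxylic acid and diazo chemistry, and photolysis limits scale. A7 still has hydrogen at D6 (C9), so it stands no further than 8; the bay oxygen would still have to be introduced, now beside a C1 hydroxyl that must first be capped.
- Comparison: the chosen route reaches 8 in five steps from three catalogue compounds by standard couplings and keeps its risk for the dioxin.

Key step: step 12

## Route

Assumption: compounds 1, 3, 13 and 20 are taken as commercial, and the labels B1–B6 and D1–D6 are those defined in the analysis.

Step 1
Reactants: 1 4-(benzyloxy)-3-methoxybenzaldehyde (O-benzylvanillin)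
Product: 2 4-(benzyloxy)-2-bromo-5-methoxybenzaldehyde
Conditions: Br2, NaOAc, AcOH, rt
Reagents that add atoms: bromine, BrBr
Why: Electrophilic aromatic bromination goes para to the methoxy group (C6 of the vanillin ring), the usual site for 4-O-alkylvanillins; sodium acetate buffers the HBr so the benzyl ether survives.

Step 2
Reactants: 2 4-(benzyloxy)-2-bromo-5-methoxybenzaldehyde; 3 2,4-dimethoxyphenylboronic acid
Product: 4 4-(benzyloxy)-2-(2,4-dimethoxyphenyl)-5-methoxybenzaldehyde
Conditions: Pd(PPh3)4 (5 mol %), K2CO3, DME/H2O, 85 °C
Reagents that add atoms: none
Why: Suzuki–Miyaura coupling; the ortho-formyl group speeds oxidative addition of the bromide to zerovalent palladium, and each partner has only one ortho substituent at the new bond (D5–C9b).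

Step 3
Reactants: 4 4-(benzyloxy)-2-(2,4-dimethoxyphenyl)-5-methoxybenzaldehyde
Product: 6 4-(benzyloxy)-2-(2,4-dimethoxyphenyl)-5-methoxyphenol, via aryl formate 5 (not isolated)
Conditions: mCPBA, CH2Cl2, 0 °C → rt; then K2CO3 (cat.), MeOH, rt
Reagents that add atoms: 3-chloroperoxybenzoic acid, O=C(OO)c1cccc(Cl)c1
Why: Baeyer–Villiger (Dakin-type) oxidation; the para-benzyloxy group makes the aryl group migrate in preference to hydride, and the formate is removed by methanolysis to give the D4 phenol.

Step 4
Reactants: 6 4-(benzyloxy)-2-(2,4-dimethoxyphenyl)-5-methoxyphenol
Product: 7 8-(benzyloxy)-1,3,7-trimethoxydibenzo[b,d]furan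
Conditions: Pd(OAc)2 (5 mol %), 1,3-bis(2,6-diisopropylphenyl)imidazol-2-ylidene (10 mol %), 4,5-diazafluoren-9-one (10 mol %), MesCO2Na, K2CO3, mesitylene, air, 120 °C
Reagents that add atoms: none
Why: Phenol-directed C–H activation and C–O cyclisation by divalent palladium: the phenoxide binds the metal, metalation occurs at the only free ortho carbon of ring F, and C–O reductive elimination closes the furan while air reoxidises zerovalent palladium. The benzyl ether on D1 leaves a single phenol to direct the metal.

Step 5
Reactants: 7 8-(benzyloxy)-1,3,7-trimethoxydibenzo[b,d]furan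
Product: 8 1,3,7-trimethoxydibenzo[b,d]furan-8-ol
Conditions: H2 (1 atm), Pd/C, EtOAc/MeOH, rt
Reagents that add atoms: none
Why: Hydrogenolysis of the benzyl ether frees the D1 hydroxyl, which is needed to direct the next step; methyl ethers and the dibenzofuran are inert.

Step 6
Reactants: 8 1,3,7-trimethoxydibenzo[b,d]furan-8-ol
Product: 9 8-hydroxy-1,3,7-trimethoxydibenzo[b,d]furan-9-carbaldehyde
Conditions: MgCl2, Et3N, (CH2O)n, MeCN, reflux
Reagents that add atoms: formaldehyde (as paraformaldehyde), C=O
Why: Casiraghi–Skattebøl ortho-formylation: the magnesium phenoxide delivers formaldehyde to the ortho carbon through a six-membered chelate, and a second formaldehyde oxidises the benzylic alkoxide by hydride transfer. C7 is blocked by its methoxy group, so only C9 (D6) can react, and without phenoxide delivery the reagent is too weak an electrophile to attack ring F.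

Step 7
Reactants: 9 8-hydroxy-1,3,7-trimethoxydibenzo[b,d]furan-9-carbaldehyde
Product: 10 1,3,7-trimethoxy-8-[2-(trimethylsilyl)ethoxy]dibenzo[b,d]furan-9-carbaldehyde
Conditions: Me3SiCH2CH2OH, PPh3, DIAD, THF, 0 °C → rt
Reagents that add atoms: 2-(trimethylsilyl)ethanol, C[Si](C)(C)CCO
Why: Mitsunobu etherification of a phenol made more acidic by the ortho-formyl group. The resulting alkyl ether cannot migrate to the neighbouring oxygen, survives peracid and carbonate, and is later cleaved without releasing a carbon electrophile.

Step 8
Reactants: 10 1,3,7-trimethoxy-8-[2-(trimethylsilyl)ethoxy]dibenzo[b,d]furan-9-carbaldehyde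
Product: 12 1,3,7-trimethoxy-8-[2-(trimethylsilyl)ethoxy]dibenzo[b,d]furan-9-ol, via aryl formate 11 (not isolated)
Conditions: mCPBA, CH2Cl2, 0 °C → rt; then K2CO3 (cat.), MeOH, 0 °C
Reagents that add atoms: 3-chloroperoxybenzoic acid, O=C(OO)c1cccc(Cl)c1
Why: Baeyer–Villiger oxidation; the ortho-alkoxy group on the migrating carbon favours aryl migration, and methanolysis of the formate frees the D6 phenol while D1 stays masked.

Step 9
Reactants: 13 2,3-dichloro-1,4-benzoquinone
Product: 14 2,3-dichloro-5-methoxy-1,4-benzoquinone
Conditions: MeOH, ZnCl2, rt (13 2 equiv; the second equivalent is the oxidant)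
Reagents that add atoms: methanol, CO
Why: Lewis acid-promoted conjugate addition of methanol to the unsubstituted enone carbon, enolisation to the methoxyhydroquinone and oxidation by the more oxidising 13. The chlorine-bearing carbons do not react with neutral methanol, and the remaining C–H is the alpha carbon of the new vinylogous ester, so the reaction should stop at one methoxy group.

Step 10
Reactants: 12 1,3,7-trimethoxy-8-[2-(trimethylsilyl)ethoxy]dibenzo[b,d]furan-9-ol; 14 2,3-dichloro-5-methoxy-1,4-benzoquinone
Product: 15 3-chloro-5-methoxy-2-({1,3,7-trimethoxy-8-[2-(trimethylsilyl)ethoxy]dibenzo[b,d]furan-9-yl}oxy)-1,4-benzoquinone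
Conditions: Cs2CO3, MeCN, −20 → 0 °C; 12 added slowly to 14 (1.5 equiv)
Reagents that add atoms: none
Why: Addition–elimination of the D6 phenoxide on a haloquinone. The C1 carbonyl of 14 is a vinylogous ester of the C5 methoxy group, so attack goes to C2 (the later B5), which is conjugated to the undeactivated C4 carbonyl; the methoxy group also deactivates the only C–H position. Excess quinone and inverse addition limit displacement of the second chloride, and with D1 masked no transposition is possible.

Step 11
Reactants: 15 3-chloro-5-methoxy-2-({1,3,7-trimethoxy-8-[2-(trimethylsilyl)ethoxy]dibenzo[b,d]furan-9-yl}oxy)-1,4-benzoquinone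
Product: 16 3-chloro-2-[(8-hydroxy-1,3,7-trimethoxydibenzo[b,d]furan-9-yl)oxy]-5-methoxy-1,4-benzoquinone
Conditions: CF3CO2H, CH2Cl2, 0 °C → rt
Reagents that add atoms: none
Why: Acidolysis of the 2-(trimethylsilyl)ethyl ether through a beta-silyl-stabilised cation that fragments to ethene, so no carbon electrophile is set free toward ring F. The acid keeps the D1 phenol protonated, so 16 can be isolated before base is added.

Step 12
Reactants: 16 3-chloro-2-[(8-hydroxy-1,3,7-trimethoxydibenzo[b,d]furan-9-yl)oxy]-5-methoxy-1,4-benzoquinone
Product: 17 dioxin-fused quinone: 5-methoxy-1,4-benzoquinone whose C2 and C3 are bonded through oxygen to C9 and C8 of 1,3,7-trimethoxydibenzofuran (ring B as quinone; B1 and B4 are C=O, B2 is OMe)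
Conditions: Cs2CO3, MeCN (0.005 M), 0 °C → rt, Ar
Reagents that add atoms: none
Why: The cesium phenoxide at D1 adds to B6, the chlorine-bearing carbon beta to the B4 carbonyl, and the enolate expels chloride to restore the quinone, now fused to the dioxin; the C–O bond forms by addition–elimination on a vinylogous acid chloride, without copper and without a nitro group. The closest known reaction type is the condensation of phenols and catechols with 2,3-dihalo-1,4-quinones, which gives aryloxyquinones and dioxin-fused quinones under carbonate or amine bases. The dioxin ring closes in the 6-endo-trig mode, the nucleophile being held beside B6 by the D6–O–B5 ether from step 10. No stereocenter is formed. The selectivity needed is attack at B6 and not ipso attack at B5, which would give a five-membered spiro adduct and, by opening toward the bay, move the quinone from the D6 to the D1 oxygen (a Smiles-type transposition) and reverse the orientation of ring B. Three features work against that path: only the B6 adduct has chloride to lose and so collapses irreversibly; opening the spiro adduct toward the bay would free a phenoxide pressed against the C1 methoxy oxygen of ring F, which is unfavourable with the large, poorly chelating cesium ion in an aprotic solvent; and if the two mono-ethers equilibrate all the same, closure through the unhindered and more electron-rich D1 oxygen should remain the faster ring closure. High dilution keeps the phenoxide from attacking a second quinone.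

Step 13
Reactants: 17 dioxin-fused quinone
Product: 18 dioxin hydroquinone (B1 OH, B4 OH, B2 OMe; dibenzofuran part unchanged)
Conditions: Na2S2O4, EtOAc/H2O, rt, Ar
Reagents that add atoms: none
Why: Dithionite reduction of a quinone to its hydroquinone; the two carbonyls become the B1 and B4 hydroxyls, and the product is used at once under argon because it re-oxidises easily.

Step 14
Reactants: 18 dioxin hydroquinone
Product: 19 B4 methyl ether of 18 (B1 OH free; B2 and B4 OMe)
Conditions: MeI (1.05 equiv), K2CO3, acetone, 0 °C → rt, Ar
Reagents that add atoms: iodomethane, CI
Why: Mono-O-alkylation of a hydroquinone at its less hindered hydroxyl: B4 has the B3 hydrogen as neighbour, whereas B1 is flanked by the B2 methoxy group (to which it can hydrogen-bond) and the dioxin oxygen.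

Step 15
Reactants: 19 B4 methyl ether of 18; 20 1-bromo-3,5-dimethoxybenzene
Product: 21 heptamethyl ether of the target (ring A attached through oxygen at B1; all seven hydroxyls as OMe)
Conditions: CuI (20 mol %), N,N-dimethylglycine hydrochloride (40 mol %), Cs2CO3, 1,4-dioxane, 100 °C, Ar
Reagents that add atoms: none
Why: Ullmann diaryl ether synthesis under ligand-accelerated catalysis by monovalent copper, which tolerates electron-rich aryl bromides and ortho-substituted phenoxides; B1 is the only free hydroxyl.

Step 16
Reactants: 21 heptamethyl ether of the target
Product: 22 target CNP0256302.0 (ring A 3,5-dihydroxyphenoxy at B1; OH at B2, B4, D2 and at C1 and C3 of ring F)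
Conditions: BBr3 (excess), CH2Cl2, −78 °C → rt; then H2O
Reagents that add atoms: none
Why: Lewis acid cleavage of aryl methyl ethers via bromide attack on the O-methyl group of the borane adduct; diaryl ethers and the furan have no alkyl carbon to attack and are retained.

## Compound list

1 | 4-(benzyloxy)-3-methoxybenzaldehyde (O-benzylvanillin) | COc1cc(C=O)ccc1OCc1ccccc1 | starting material
2 | 4-(benzyloxy)-2-bromo-5-methoxybenzaldehyde | COc1cc(C=O)c(Br)cc1OCc1ccccc1 | intermediate
3 | 2,4-dimethoxyphenylboronic acid | COc1ccc(B(O)O)c(OC)c1 | starting material
4 | 4-(benzyloxy)-2-(2,4-dimethoxyphenyl)-5-methoxybenzaldehyde | COc1ccc(-c2cc(OCc3ccccc3)c(OC)cc2C=O)c(OC)c1 | intermediate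
5 | 4-(benzyloxy)-2-(2,4-dimethoxyphenyl)-5-methoxyphenyl formate | COc1ccc(-c2cc(OCc3ccccc3)c(OC)cc2OC=O)c(OC)c1 | intermediate
6 | 4-(benzyloxy)-2-(2,4-dimethoxyphenyl)-5-methoxyphenol | COc1ccc(-c2cc(OCc3ccccc3)c(OC)cc2O)c(OC)c1 | intermediate
7 | 8-(benzyloxy)-1,3,7-trimethoxydibenzo[b,d]furan | COc1cc(OC)c2c(c1)oc1cc(OC)c(OCc3ccccc3)cc12 | intermediate
8 | 1,3,7-trimethoxydibenzo[b,d]furan-8-ol | COc1cc(OC)c2c(c1)oc1cc(OC)c(O)cc12 | intermediate
9 | 8-hydroxy-1,3,7-trimethoxydibenzo[b,d]furan-9-carbaldehyde | COc1cc(OC)c2c(c1)oc1cc(OC)c(O)c(C=O)c12 | intermediate
10 | 1,3,7-trimethoxy-8-[2-(trimethylsilyl)ethoxy]dibenzo[b,d]furan-9-carbaldehyde | COc1cc(OC)c2c(c1)oc1cc(OC)c(OCC[Si](C)(C)C)c(C=O)c12 | intermediate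
11 | 1,3,7-trimethoxy-8-[2-(trimethylsilyl)ethoxy]dibenzo[b,d]furan-9-yl formate | COc1cc(OC)c2c(c1)oc1cc(OC)c(OCC[Si](C)(C)C)c(OC=O)c12 | intermediate
12 | 1,3,7-trimethoxy-8-[2-(trimethylsilyl)ethoxy]dibenzo[b,d]furan-9-ol | COc1cc(OC)c2c(c1)oc1cc(OC)c(OCC[Si](C)(C)C)c(O)c12 | intermediate
13 | 2,3-dichloro-1,4-benzoquinone | O=C1C=CC(=O)C(Cl)=C1Cl | starting material
14 | 2,3-dichloro-5-methoxy-1,4-benzoquinone | COC1=CC(=O)C(Cl)=C(Cl)C1=O | intermediate
15 | 3-chloro-5-methoxy-2-({1,3,7-trimethoxy-8-[2-(trimethylsilyl)ethoxy]dibenzo[b,d]furan-9-yl}oxy)-1,4-benzoquinone | COc1cc2oc3cc(OC)cc(OC)c3c2c(OC2=C(Cl)C(=O)C(OC)=CC2=O)c1OCC[Si](C)(C)C | intermediate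
16 | 3-chloro-2-[(8-hydroxy-1,3,7-trimethoxydibenzo[b,d]furan-9-yl)oxy]-5-methoxy-1,4-benzoquinone | COc1cc2oc3cc(OC)cc(OC)c3c2c(OC2=C(Cl)C(=O)C(OC)=CC2=O)c1O | intermediate
17 | dioxin-fused quinone (5-methoxy-1,4-benzoquinone with C2–O–C9 and C3–O–C8 links to 1,3,7-trimethoxydibenzofuran) | COc1cc2oc3cc(OC)cc(OC)c3c2c2c1OC1=C(O2)C(=O)C=C(OC)C1=O | intermediate
18 | dioxin hydroquinone (B1 OH, B4 OH, B2 OMe) | COc1cc2oc3cc(OC)cc(OC)c3c2c2c1Oc1c(O2)c(O)cc(OC)c1O | intermediate
19 | B4 methyl ether of 18 (B1 OH free) | COc1cc2oc3cc(OC)cc(OC)c3c2c2c1Oc1c(O2)c(OC)cc(OC)c1O | intermediate
20 | 1-bromo-3,5-dimethoxybenzene | COc1cc(Br)cc(OC)c1 | starting material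
21 | heptamethyl ether of the target | COc1cc(OC)cc(Oc2c(OC)cc(OC)c3c2Oc2c(OC)cc4oc5cc(OC)cc(OC)c5c4c2O3)c1 | intermediate
22 | CNP0256302.0 (heptahydroxy compound) | Oc1cc(O)cc(Oc2c(O)cc(O)c3c2Oc2c(O)cc4oc5cc(O)cc(O)c5c4c2O3)c1 | target

## Step count and least certain steps

Total step count: 16. Longest linear sequence: 15 steps (1 to 22 through steps 1–8 and 10–16); step 9 is a one-step branch.

**Step 12 (key step).** The most likely failure is transposition of the quinone between the two catechol oxygens by ipso attack at B5 before the ring closes, which would give the dioxin with ring B turned round. Closure may also be sluggish, because B6 is deactivated by the B5 aryloxy group and the B2 methoxy group, and this leaves time for intermolecular substitution. The fallback sets out from 16 and returns at 18. 16 is reduced with Na2S2O4 to 3-chloro-2-[(8-hydroxy-1,3,7-trimethoxydibenzofuran-9-yl)oxy]-5-methoxybenzene-1,4-diol F1, in which the B5–O bond is an ordinary diaryl ether that cannot migrate. The D1 hydroxyl is then joined to B6 by copper-catalysed intramolecular Ullmann etherification of the aryl chloride (CuI, an N,N'-diaryloxalamide ligand, K3PO4, DMSO, 120 °C, strict exclusion of air). This gives 18 directly and makes step 13 unnecessary.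

**Step 10.** Electron transfer from the electron-rich bay phenoxide to the quinone may lead to oxidative decomposition; the hindered phenoxide may react slowly at the fully substituted carbon; and substitution may stray to the second chloride. The fallback sets out from 12 and 13 and returns at 15. 12 is joined to the parent quinone 13 (Cs2CO3, MeCN, −20 °C), which is symmetrical, so the first substitution poses no regiochemical question, and more electrophilic than 14. The product is 2-chloro-3-({1,3,7-trimethoxy-8-[2-(trimethylsilyl)ethoxy]dibenzofuran-9-yl}oxy)-1,4-benzoquinone F2. The B2 methoxy group is then introduced by ZnCl2-promoted addition of methanol and re-oxidation with tetrachloro-1,4-benzoquinone. The aryloxy group at B5 deactivates the B1 carbonyl and so steers methanol to B2, giving 15.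

**Step 6.** Formylation may fail at the crowded bay carbon C9, or formaldehyde may condense with the very nucleophilic ring F. The fallback sets out from 8 and returns at 9, delivering the carbon by a sigmatropic shift instead of an external electrophile. 8 is allylated (allyl bromide, K2CO3, acetone) to 8-(allyloxy)-1,3,7-trimethoxydibenzofuran F3. Claisen rearrangement (N,N-diethylaniline, 190 °C) moves the allyl group to C9, the only free ortho position, giving 9-allyl-1,3,7-trimethoxydibenzofuran-8-ol F4. Isomerisation (RuHCl(CO)(PPh3)3 cat., toluene, 80 °C) gives 1,3,7-trimethoxy-9-[(E)-prop-1-enyl]dibenzofuran-8-ol F5, and Lemieux–Johnson cleavage (OsO4 cat., NaIO4, 2,6-lutidine, dioxane/H2O) gives 9.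

**Step 14.** Site selectivity between the B4 and B1 hydroxyls may be poor, double methylation may occur, and the hydroquinone may re-oxidise to 17. The fallback sets out from 18 and returns at 19, replacing kinetic mono-alkylation by exhaustive alkylation and selective cleavage. 18 is methylated at both hydroxyls (MeI excess, K2CO3, acetone) to the hexamethoxy dioxin F6 (B1 and B4 both OMe). The B1 methyl ether is the only methoxy group flanked by two oxygen substituents, and it is cleaved selectively by chelation-controlled demethylation (AlCl3, CH2Cl2, 0 °C), as known for the central ether of 1,2,3-trioxygenated arenes, to give 19.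

**Step 9.** Methanol may displace chloride, or a second addition may follow the first. The fallback sets out from 13 and returns at 14. Thiele–Winter acetoxylation (Ac2O, BF3·OEt2) gives 5,6-dichlorobenzene-1,2,4-triyl triacetate F7. Acid methanolysis (HCl, MeOH) gives 5,6-dichlorobenzene-1,2,4-triol F8, which FeCl3 oxidises to 2,3-dichloro-5-hydroxy-1,4-benzoquinone F9. O-Methylation of this vinylogous acid (MeI, Ag2O, CHCl3) gives 14.

## Further compounds

F1 | step 12 | 3-chloro-2-[(8-hydroxy-1,3,7-trimethoxydibenzofuran-9-yl)oxy]-5-methoxybenzene-1,4-diol | COc1cc2oc3cc(OC)cc(OC)c3c2c(Oc2c(Cl)c(O)c(OC)cc2O)c1O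
F2 | step 10 | 2-chloro-3-({1,3,7-trimethoxy-8-[2-(trimethylsilyl)ethoxy]dibenzofuran-9-yl}oxy)-1,4-benzoquinone | COc1cc2oc3cc(OC)cc(OC)c3c2c(OC2=C(Cl)C(=O)C=CC2=O)c1OCC[Si](C)(C)C
F3 | step 6 | 8-(allyloxy)-1,3,7-trimethoxydibenzofuran | COc1cc(OC)c2c(c1)oc1cc(OC)c(OCC=C)cc12
F4 | step 6 | 9-allyl-1,3,7-trimethoxydibenzofuran-8-ol | COc1cc(OC)c2c(c1)oc1cc(OC)c(O)c(CC=C)c12
F5 | step 6 | 1,3,7-trimethoxy-9-[(E)-prop-1-enyl]dibenzofuran-8-ol | COc1cc(OC)c2c(c1)oc1cc(OC)c(O)c(/C=C/C)c12
F6 | step 14 | hexamethoxy dioxin (B1,B4-dimethyl ether of 18) | COc1cc2oc3cc(OC)cc(OC)c3c2c2c1Oc1c(O2)c(OC)cc(OC)c1OC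
F7 | step 9 | 5,6-dichlorobenzene-1,2,4-triyl triacetate | CC(=O)Oc1cc(OC(C)=O)c(Cl)c(Cl)c1OC(C)=O
F8 | step 9 | 5,6-dichlorobenzene-1,2,4-triol | Oc1cc(O)c(Cl)c(Cl)c1O
F9 | step 9 | 2,3-dichloro-5-hydroxy-1,4-benzoquinone | OC1=CC(=O)C(Cl)=C(Cl)C1=O
A1 | alternative 1 | twelve-membered diaryl ether with a tetraisopropyldisiloxane bridge between the D6 oxygen and the C1 oxygen of ring F (D1 benzyloxy, D2 and C3 methoxy) | COc1cc2cc(c1OCc1ccccc1)O[Si](C(C)C)(C(C)C)O[Si](C(C)C)(C(C)C)Oc1cc(OC)cc(c1)O2
A2 | alternative 1 | 8-(benzyloxy)-3,7-dimethoxydibenzofuran with the 1- and 9-oxygens bridged by tetraisopropyldisiloxane-1,3-diyl | COc1cc2oc3cc(OC)cc4c3c2c(c1OCc1ccccc1)O[Si](C(C)C)(C(C)C)O[Si](C(C)C)(C(C)C)O4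
A3 | alternative 2 | 3-(benzyloxy)-2-(2-fluoro-4,6-dimethoxyphenyl)-4-hydroxy-4-(1-methoxyvinyl)cyclobut-2-en-1-one (racemic) | O=C1C(c2c(F)cc(OC)cc2OC)=C(OCc2ccccc2)C1(O)C(OC)=C
A4 | alternative 2 | 3-(benzyloxy)-2-(2-fluoro-4,6-dimethoxyphenyl)-5-methoxybenzene-1,4-diol | Oc1cc(OC)c(O)c(OCc2ccccc2)c1-c1c(F)cc(OC)cc1OC
A5 | alternative 3 | 1-[5-(benzyloxy)-6-methoxy-1-benzofuran-2-yl]-2-diazoethan-1-one | COc1cc2oc(C(=O)C=[N+]=[N-])cc2cc1OCc1ccccc1
A6 | alternative 3 | ethoxyacetylene | C#COCC
A7 | alternative 3 | 8-(benzyloxy)-3-ethoxy-7-methoxydibenzofuran-1-ol | COc1cc2oc3cc(OCC)cc(O)c3c2cc1OCc1ccccc1
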